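A constant we can read from these runs and carry to a new flask is a rate. We take the runs in slow motion to find it.

| setting | Thursday's | Tuesday's | flask |
|---|---|---|---|
| substrate | 0.10 M | 0.15 M | 0.20 M |
| remark | run made earlier | run made earlier |  |
| time |  |  | 12 d |

| run | time / d | isomer of the product A / % | target / % | substrate / % |
|---|---|---|---|---|
| Thursday's | 1.25 | 8.3 | 16.2 | 10.4 |
| Thursday's | 3.00 | 26.7 | 11.8 | 0.4 |
| Thursday's | 6.00 | 40.5 | 7.2 | 0 |
| Thursday's | 10.0 | 47.3 | 2.5 | 0 |
| Tuesday's | 2.50 | 22.2 | 14.1 | 0 |
| Tuesday's | 5.00 | 36.8 | 5.4 | 1.4 |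
| Tuesday's | 8.00 | 44.0 | 2.7 | 1.1 |
| Tuesday's | 10.0 | 48.9 | 1.2 | 1.8 |

(standard deviation of a reading: 1 percentage point)

1. ratio of isomer of the product A to target at 5.0 h
2. ratio of isomer of the product A to target at 12 d

- the numbers in the tables scatter with a standard deviation of 1 percentage point

First instants. In Thursday's run, substrate is down to 10.4 % by 1.25 d, a first-order fall of 1.81 d⁻¹. Target leads then, at 16.2 % against 8.3 % of the isomer of the product A. Suppose target grows with time and the isomer with its square. The ratio then scales with time, and our early reckoning for the new flask is: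

ratio at 5.0 h = 0.0854

Middle. By 3.00 d in Thursday's run, the isomer stands higher than target, at 26.7 % against 11.8 %.

End. Now watch target fall. Thursday's readings give 0.222 d⁻¹ and Tuesday's give 0.329 d⁻¹. Their ten-day targets differ by 1.3 points, with a scatter of 1 point on each reading. We therefore read the gap as scatter, whereas the forecast reads it as a rise with charge. We take the mean:

late fall rate = 0.275 d⁻¹

This late fall rate is our reading of a first-order constant for target's fraction of the charge. From the ten-day means, with the isomer held at its mean, our reckoning for the new flask is: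

target at 12 d = 1.07 %

ratio at 12 d = 45.1

The forecast gives 0.1 and 100, and of the late one says: “This is very uncertain”.

The flask at 0.20 M gives 0.154 at 5.0 h and 40.3 at 12 d.

    target ⇌ isomer of the product B (K = 0.530, k = 5.40 × 10⁻⁶ s⁻¹)
    substrate → decomposition product (k = 3.90 × 10⁻⁸ s⁻¹)
    substrate → intermediate (k = 2.10 × 10⁻⁵ s⁻¹)
    intermediate ⇌ target (K = 0.390, k = 2.50 × 10⁻⁵ s⁻¹)
    target → over-reaction product (k = 6.20 × 10⁻⁶ s⁻¹)
    intermediate ⇌ isomer of the product A (K = 250, k = 2.50 × 10⁻⁶ s⁻¹)

At 0.382 d in this flask, target is made 3.83 times faster than it is used up, each step taken net. At 12.0 d in this flask the making is slower than the using, at 0.543 of it. Run from the flask's 5.56 % of target at 6.00 d, the late fall rate gives 1.07 % at 12 d, and the flask holds 1.24 %.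

With 0.34 M of substrate, the late fall rate, reckoned on fractions of the charge, again gives 1.07 % of target and a ratio of 45.1. The computed neighbour flask holds 1.24 % of target, at a ratio of 40.3.

The earlier runs and the new flask were generated by integration with made-up constants.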